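**Plan**
- Retrosynthesis: the two sulfate S–O bonds and the three O–benzyl bonds are cut first, leaving a diaryl ether phenol. Ring A (numbered from the aryloxy carbon, C1) is then cut at C2–C3 and C1–C6, giving an ethynyl ether of ring B and a four-carbon cyclobutenone.
- Enabling feature: ring A is a benzene with oxygen on C1, C3 and C5, each in a different state (aryl ether, sulfate, free OH). A ketene carbonyl (C3–OH), a 3-alkoxy group on the cyclobutenone (C5–O) and an ynol ether oxygen (C1–O) map onto this all-meta pattern and emerge already distinguished.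
- Forward: ring B starts as 3,5-bis(benzyloxy)phenol. Para-oxidation and reduction add its fourth oxygen, the open hydroxyl is silylated, and the hindered hydroxyl becomes the ethynyl ether. Ring A is then built on that alkyne by benzannulation, the only ring-forming step.
- Endgame: desilylation, sulfation of the two free phenols, hydrogenolysis of the three benzyl ethers.
- Stereochemistry: the target has no stereocentre, stereogenic axis or configured double bond, so nothing has to be set or preserved.

Key step: step 7

Remark: the target is achiral and is drawn as the free bis(hydrogen sulfate); the sulfates are carried as sodium salts and the acid form is released on an H+ resin in the last operation, because aryl hydrogen sulfates hydrolyse when kept in acid.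

**Route**

Step 1
Reactants: 1 3,5-bis(benzyloxy)phenol
Product: 2 2,6-bis(benzyloxy)-1,4-benzoquinone
Conditions: (KSO3)2NO (2.2 equiv), KH2PO4, acetone–H2O, 0 °C → rt
Reagents that add atoms: potassium nitrosodisulfonate (Fremy's salt), [K+].[K+].[O]N(S(=O)(=O)[O-])S(=O)(=O)[O-]
Why: Teuber oxidation: Fremy's radical abstracts the phenolic hydrogen and a second equivalent couples at the free para carbon (the one between the two benzyloxy groups), so loss of imidodisulfonate should give the para-quinone with the new oxygen where ring B needs it.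

Step 2
Reactants: 2 2,6-bis(benzyloxy)-1,4-benzoquinone
Product: 3 2,6-bis(benzyloxy)benzene-1,4-diol
Conditions: Na2S2O4, EtOAc–H2O, rt, Ar; used crude
Reagents that add atoms: none
Why: Dithionite reduction of a benzoquinone to the hydroquinone is fast in a two-phase system and, unlike hydrogenation, leaves the benzyl ethers alone.

Step 3
Reactants: 3 2,6-bis(benzyloxy)benzene-1,4-diol
Product: 4 2,6-bis(benzyloxy)-4-(triisopropylsilyloxy)phenol
Conditions: i-Pr3SiCl (1.05 equiv), imidazole, DMF, 0 °C
Reagents that add atoms: chlorotri(propan-2-yl)silane, CC(C)[Si](Cl)(C(C)C)C(C)C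
Why: Silylation of a phenol with a bulky chlorosilane and imidazole should occur at the C4 hydroxyl, which has two ortho hydrogens, and spare the C1 hydroxyl that is buried between two benzyloxy groups.

Step 4
Reactants: 4 2,6-bis(benzyloxy)-4-(triisopropylsilyloxy)phenol; 5 trichloroethylene
Product: 7 {3,5-bis(benzyloxy)-4-[(E)-1,2-dichloroethenoxy]phenoxy}triisopropylsilane, via potassium phenoxide 6 (not isolated)
Conditions: KH (2 equiv), THF, 0 °C; Cl2C=CHCl (1.2 equiv), 0 °C → rt
Reagents that add atoms: none
Why: First stage of the trichloroethylene route to ynol ethers: the potassium phenoxide adds to dichloroacetylene formed in situ by dehydrochlorination, anti addition giving the (E)-1,2-dichlorovinyl ether, and the hydride base leaves silyl and benzyl ethers untouched.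

Step 5
Reactants: 7 {3,5-bis(benzyloxy)-4-[(E)-1,2-dichloroethenoxy]phenoxy}triisopropylsilane
Product: 10 1,3-bis(benzyloxy)-2-(ethynyloxy)-5-(triisopropylsilyloxy)benzene, via chloroethynyl ether 8 (not isolated), via lithium aryloxyacetylide 9 (not isolated)
Conditions: n-BuLi (2.4 equiv), THF, −78 → −40 °C; MeOH, −78 °C; neutral work-up, filtration through basic alumina, used at once
Reagents that add atoms: none
Why: Second stage of the same route: butyllithium eliminates HCl to the chloroalkyne and then exchanges chlorine for lithium, methanol protonates the acetylide, and at −78 °C neither the aryl silyl ether nor the benzyl ethers should be attacked.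

Step 6
Reactants: 11 3-ethoxycyclobut-2-en-1-one; 12 benzyl alcohol
Product: 13 3-(benzyloxy)cyclobut-2-en-1-one
Conditions: BnOH (2 equiv), camphorsulfonic acid (5 mol %), PhMe, 40 °C, 100 mbar (EtOH stripped off)
Reagents that add atoms: none
Why: Acid-catalysed alkoxy exchange of a vinylogous ester (addition of the alcohol at C3 of the protonated enone, loss of ethanol), as known for 3-alkoxyenones and squarate esters, should be driven to the benzyl ether by stripping out the ethanol.

Step 7
Reactants: 10 1,3-bis(benzyloxy)-2-(ethynyloxy)-5-(triisopropylsilyloxy)benzene; 13 3-(benzyloxy)cyclobut-2-en-1-one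
Product: 18 3-(benzyloxy)-5-[2,6-bis(benzyloxy)-4-(triisopropylsilyloxy)phenoxy]phenol, via vinylketene 14 (not isolated), via vinylcyclobutenone 15 (not isolated), via dienylketene 16 (not isolated), via cyclohexadienone 17 (not isolated)
Conditions: 13 (1.2 equiv, added over 4 h), PhMe (0.1 M in 10), 110 °C, Ar
Reagents that add atoms: none
Why: Heat opens cyclobutenone 13 by a reversible four-electron electrocyclic reaction to vinylketene 14, whose ketene C=C adds [2+2] to the electron-rich triple bond of 10 to give 4-vinylcyclobutenone 15; a second four-electron opening gives dienylketene 16, which closes ring A by a thermal disrotatory six-electron electrocyclisation to dienone 17 and tautomerises to phenol 18. This is a Danheiser benzannulation of a cyclobutenone with an alkynyl ether, applied here to an aryloxyacetylene and a 3-alkoxycyclobutenone. With ring A numbered from the aryloxy carbon, the cycloaddition makes C2–C3 and C1–C6, and the C3–C4 bond cut in the first opening is re-made in the six-electron closure, the only ring-forming event. No stereocentre results: the sp3 carbon of 15 is lost on opening, and because that opening is reversible only the isomer of 16 with the ketene and enol ether arms cis is drained toward 18. The one selectivity needed is the orientation of the [2+2], and the ynol ether secures it, since its nucleophilic terminal carbon bonds to the electrophilic ketene carbonyl carbon and so places the aryloxy group meta to both the new hydroxyl and the benzyloxy group. The hindered ring B oxygen enters on an sp carbon, so its two ortho benzyloxy groups should not slow the bond-forming steps, and slow addition of 13 keeps the ketene scarce relative to the alkyne.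

Step 8
Reactants: 18 3-(benzyloxy)-5-[2,6-bis(benzyloxy)-4-(triisopropylsilyloxy)phenoxy]phenol
Product: 19 3-(benzyloxy)-5-[2,6-bis(benzyloxy)-4-hydroxyphenoxy]phenol
Conditions: Bu4NF (1.2 equiv), AcOH (1.2 equiv), THF, 0 °C
Reagents that add atoms: none
Why: Fluoride-induced cleavage of the aryl silyl ether, buffered with acetic acid so that the electron-rich phenols are not exposed as naked phenoxides, leaves the benzyl ethers and the diaryl ether alone.

Step 9
Reactants: 19 3-(benzyloxy)-5-[2,6-bis(benzyloxy)-4-hydroxyphenoxy]phenol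
Product: 21 disodium 3-(benzyloxy)-5-[2,6-bis(benzyloxy)-4-(sulfonatooxy)phenoxy]phenyl sulfate, via bis(pyridinium) bis-sulfate 20 (not isolated)
Conditions: SO3·pyridine (6 equiv), pyridine, rt → 40 °C; aq NaHCO3 to pH 8; C18 chromatography
Reagents that add atoms: sulfur trioxide–pyridine complex, O=S(=O)([O-])[n+]1ccccc1; sodium hydrogen carbonate, [Na+].OC(=O)[O-]
Why: O-Sulfation of phenols with the sulfur trioxide–pyridine complex is routine, only the two hydroxyls that are to be sulfated are free so no site selectivity is asked for, and exchange to the sodium salt gives a form that is stable to storage and to hydrogenation.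

Step 10
Reactants: 21 disodium 3-(benzyloxy)-5-[2,6-bis(benzyloxy)-4-(sulfonatooxy)phenoxy]phenyl sulfate
Product: 23 3-hydroxy-5-[2,6-dihydroxy-4-(sulfooxy)phenoxy]phenyl hydrogen sulfate (CNP0460023.0), via debenzylated disodium salt 22 (not isolated)
Conditions: H2 (1 atm), 10% Pd/C, MeOH–H2O, rt; filter; Dowex 50W-X8 (H+), H2O, 0 °C; freeze-dry
Reagents that add atoms: none
Why: Catalytic hydrogenolysis of benzyl aryl ethers over palladium does not touch aryl sulfate salts or the diaryl ether, and brief cold contact with a sulfonic acid resin exchanges sodium for hydrogen to release the bis(hydrogen sulfate) as drawn.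

**Compound list**

1 | 3,5-bis(benzyloxy)phenol | Oc1cc(OCc2ccccc2)cc(OCc2ccccc2)c1 | starting material
2 | 2,6-bis(benzyloxy)cyclohexa-2,5-diene-1,4-dione | O=C1C=C(OCc2ccccc2)C(=O)C(OCc2ccccc2)=C1 | intermediate
3 | 2,6-bis(benzyloxy)benzene-1,4-diol | Oc1cc(OCc2ccccc2)c(O)c(OCc2ccccc2)c1 | intermediate
4 | 2,6-bis(benzyloxy)-4-(triisopropylsilyloxy)phenol | Oc1c(OCc2ccccc2)cc(O[Si](C(C)C)(C(C)C)C(C)C)cc1OCc1ccccc1 | intermediate
5 | trichloroethylene | ClC=C(Cl)Cl | starting material
6 | potassium 2,6-bis(benzyloxy)-4-(triisopropylsilyloxy)phenolate | [K+].[O-]c1c(OCc2ccccc2)cc(O[Si](C(C)C)(C(C)C)C(C)C)cc1OCc1ccccc1 | intermediate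
7 | {3,5-bis(benzyloxy)-4-[(E)-1,2-dichloroethenoxy]phenoxy}triisopropylsilane | Cl/C=C(/Cl)Oc1c(OCc2ccccc2)cc(O[Si](C(C)C)(C(C)C)C(C)C)cc1OCc1ccccc1 | intermediate
8 | {3,5-bis(benzyloxy)-4-[(chloroethynyl)oxy]phenoxy}triisopropylsilane | ClC#COc1c(OCc2ccccc2)cc(O[Si](C(C)C)(C(C)C)C(C)C)cc1OCc1ccccc1 | intermediate
9 | lithium 2-[2,6-bis(benzyloxy)-4-(triisopropylsilyloxy)phenoxy]ethynide | [Li]C#COc1c(OCc2ccccc2)cc(O[Si](C(C)C)(C(C)C)C(C)C)cc1OCc1ccccc1 | intermediate
10 | 1,3-bis(benzyloxy)-2-(ethynyloxy)-5-(triisopropylsilyloxy)benzene | C#COc1c(OCc2ccccc2)cc(O[Si](C(C)C)(C(C)C)C(C)C)cc1OCc1ccccc1 | intermediate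
11 | 3-ethoxycyclobut-2-en-1-one | CCOC1=CC(=O)C1 | starting material
12 | benzyl alcohol | OCc1ccccc1 | starting material
13 | 3-(benzyloxy)cyclobut-2-en-1-one | O=C1C=C(OCc2ccccc2)C1 | intermediate
14 | 3-(benzyloxy)buta-1,3-dien-1-one | C=C(OCc1ccccc1)C=C=O | intermediate
15 | 3-[2,6-bis(benzyloxy)-4-(triisopropylsilyloxy)phenoxy]-4-[1-(benzyloxy)ethenyl]cyclobut-2-en-1-one (racemic, transient) | O=C1C=C(Oc2c(OCc3ccccc3)cc(O[Si](C(C)C)(C(C)C)C(C)C)cc2OCc2ccccc2)C1C(=C)OCc1ccccc1 | intermediate
16 | (3E)-3-[2,6-bis(benzyloxy)-4-(triisopropylsilyloxy)phenoxy]-5-(benzyloxy)hexa-1,3,5-trien-1-one | O=C=C/C(Oc1c(OCc2ccccc2)cc(O[Si](C(C)C)(C(C)C)C(C)C)cc1OCc1ccccc1)=C\C(=C)OCc1ccccc1 | intermediate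
17 | 3-[2,6-bis(benzyloxy)-4-(triisopropylsilyloxy)phenoxy]-5-(benzyloxy)cyclohexa-2,4-dien-1-one | O=C1C=C(Oc2c(OCc3ccccc3)cc(O[Si](C(C)C)(C(C)C)C(C)C)cc2OCc2ccccc2)C=C(OCc2ccccc2)C1 | intermediate
18 | 3-(benzyloxy)-5-[2,6-bis(benzyloxy)-4-(triisopropylsilyloxy)phenoxy]phenol | Oc1cc(OCc2ccccc2)cc(Oc2c(OCc3ccccc3)cc(O[Si](C(C)C)(C(C)C)C(C)C)cc2OCc2ccccc2)c1 | intermediate
19 | 3-(benzyloxy)-5-[2,6-bis(benzyloxy)-4-hydroxyphenoxy]phenol | Oc1cc(OCc2ccccc2)cc(Oc2c(OCc3ccccc3)cc(O)cc2OCc2ccccc2)c1 | intermediate
20 | bis(pyridinium) 3-(benzyloxy)-5-[2,6-bis(benzyloxy)-4-(sulfonatooxy)phenoxy]phenyl sulfate | c1cc[nH+]cc1.c1cc[nH+]cc1.[O-]S(=O)(=O)Oc1cc(OCc2ccccc2)cc(Oc2c(OCc3ccccc3)cc(OS(=O)(=O)[O-])cc2OCc2ccccc2)c1 | intermediate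
21 | disodium 3-(benzyloxy)-5-[2,6-bis(benzyloxy)-4-(sulfonatooxy)phenoxy]phenyl sulfate | [Na+].[Na+].[O-]S(=O)(=O)Oc1cc(OCc2ccccc2)cc(Oc2c(OCc3ccccc3)cc(OS(=O)(=O)[O-])cc2OCc2ccccc2)c1 | intermediate
22 | disodium 3-hydroxy-5-[2,6-dihydroxy-4-(sulfonatooxy)phenoxy]phenyl sulfate | [Na+].[Na+].[O-]S(=O)(=O)Oc1cc(O)cc(Oc2c(O)cc(OS(=O)(=O)[O-])cc2O)c1 | intermediate
23 | 3-hydroxy-5-[2,6-dihydroxy-4-(sulfooxy)phenoxy]phenyl hydrogen sulfate | O=S(=O)(O)Oc1cc(O)cc(Oc2c(O)cc(OS(=O)(=O)O)cc2O)c1 | target

**Step count**

Total steps: 10. Longest linear sequence: 9 steps (steps 1–5 and 7–10, from compound 1); step 6 is a one-step branch.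

**Steps most likely to fail**

Step 7. The cyclobutenone and alkyne partners are an untested pairing for this annulation. The vinylogous-ester stabilisation of 13 may slow its electrocyclic opening so much that the ynol ether oligomerises before any ketene is available. Ketene 14 may also dimerise or acylate the product phenol instead of finding the alkyne. The fallback forms the diaryl ether C–O bond directly; it sets out from phenol 4 and rejoins the route at diphenol 19. 5-Bromoresorcinol would be monobenzylated (BnBr, K2CO3, acetone) to 3-(benzyloxy)-5-bromophenol F1 and silylated (i-Pr3SiCl, imidazole) to [3-(benzyloxy)-5-bromophenoxy]triisopropylsilane F2. Bromine–lithium exchange, triisopropyl borate and mild acid would give [3-(benzyloxy)-5-(triisopropylsilyloxy)phenyl]boronic acid F3. Chan–Lam coupling of F3 with 4 (Cu(OAc)2, pyridine, 4 Å sieves, CH2Cl2, air, rt) should then give {3-(benzyloxy)-5-[2,6-bis(benzyloxy)-4-(triisopropylsilyloxy)phenoxy]phenoxy}triisopropylsilane F4. Buffered fluoride as in step 8 would remove both silyl groups and deliver 19.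

Step 6. Benzyl alcohol or adventitious water may attack the strained enone at the carbonyl and open the ring to acetoacetate-type esters, or hydrolysis to the unstable 1,3-dione may outrun the exchange. The fallback makes that hydrolysis deliberate; it sets out from 11 and rejoins at 13. Dilute aqueous HCl would convert 11 into cyclobutane-1,3-dione F5. This vinylogous acid would then be O-benzylated with benzyl alcohol under Mitsunobu conditions (PPh3, DIAD, THF, 0 °C) to give 13.

Step 5. The terminal aryloxyacetylene may hydrate to the aryl acetate or oligomerise during work-up and concentration. The fallback caps the alkyne with silicon; it sets out from lithium acetylide 9 and rejoins at phenol 18. Quenching 9 with Me3SiCl instead of methanol would give {[2,6-bis(benzyloxy)-4-(triisopropylsilyloxy)phenoxy]ethynyl}trimethylsilane F6, which should tolerate chromatography and storage. Heating F6 with 13 as in step 7 (same orientation of the cycloaddition) would give 5-(benzyloxy)-3-[2,6-bis(benzyloxy)-4-(triisopropylsilyloxy)phenoxy]-2-(trimethylsilyl)phenol F7, with silicon on ring A C2. Ipso-protodesilylation of this very electron-rich position (CF3CO2H, CH2Cl2, 0 °C) would return 18.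

Further compounds
F1 | step 7 | 3-(benzyloxy)-5-bromophenol | Oc1cc(Br)cc(OCc2ccccc2)c1
F2 | step 7 | [3-(benzyloxy)-5-bromophenoxy]triisopropylsilane | CC(C)[Si](Oc1cc(Br)cc(OCc2ccccc2)c1)(C(C)C)C(C)C
F3 | step 7 | [3-(benzyloxy)-5-(triisopropylsilyloxy)phenyl]boronic acid | OB(O)c1cc(OCc2ccccc2)cc(O[Si](C(C)C)(C(C)C)C(C)C)c1
F4 | step 7 | {3-(benzyloxy)-5-[2,6-bis(benzyloxy)-4-(triisopropylsilyloxy)phenoxy]phenoxy}triisopropylsilane | CC(C)[Si](Oc1cc(OCc2ccccc2)cc(Oc2c(OCc3ccccc3)cc(O[Si](C(C)C)(C(C)C)C(C)C)cc2OCc2ccccc2)c1)(C(C)C)C(C)C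
F5 | step 6 | cyclobutane-1,3-dione | O=C1CC(=O)C1
F6 | step 5 | {[2,6-bis(benzyloxy)-4-(triisopropylsilyloxy)phenoxy]ethynyl}trimethylsilane | C[Si](C)(C)C#COc1c(OCc2ccccc2)cc(O[Si](C(C)C)(C(C)C)C(C)C)cc1OCc1ccccc1
F7 | step 5 | 5-(benzyloxy)-3-[2,6-bis(benzyloxy)-4-(triisopropylsilyloxy)phenoxy]-2-(trimethylsilyl)phenol | C[Si](C)(C)c1c(O)cc(OCc2ccccc2)cc1Oc1c(OCc2ccccc2)cc(O[Si](C(C)C)(C(C)C)C(C)C)cc1OCc1ccccc1
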